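The route rests on reading two C-bound units as O-bound ones. The pyran ring fused to ring B (O4'–C(CH3)2–CH=CH–C5') is a 1,1-dimethylpropargyl ether of O4' in disguise, and the C8 prenyl group of ring A is a 1,1-dimethylallyl ether of O7. The key step heats the (2S)-flavanone bis-ether: one tandem of aromatic Claisen shifts moves the allyl unit from O7 to C8 and turns the propargyl ether, via [3,3] shift to C5' (the only free ortho carbon, C3' being blocked by prenyl), 1,5-hydrogen shift and oxa-6π electrocyclisation, into the pyran ring. It closes the last ring and frees the 7-OH without protecting groups. The precursor comes from a chalcone by asymmetric oxa-Michael closure.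

Key step: step 7

Assumption: the cinchona thiourea of step 6 is taken to be the pseudoenantiomer that favours the 2S series.

Flavanone numbering is used throughout (O1, C2, C3, C4, C4a, C5–C8, C8a; ring B C1'–C6').

Step 1
Reactants: 1 2,4-dihydroxyacetophenone; 2 3-chloro-3-methylbut-1-yne
Product: 3 1-[2-hydroxy-4-(2-methylbut-3-yn-2-yloxy)phenyl]ethan-1-one
Conditions: K2CO3, KI, CuI (cat.), acetone, 60 °C
Reagents that add atoms: 3-chloro-3-methylbut-1-yne (2), CC(C)(Cl)C#C
Why: Copper-assisted propargylic O-alkylation of a phenoxide by the tertiary propargylic chloride should occur at the more acidic, non-chelated 4-OH, because the 2-OH stays locked in its hydrogen bond to the acetyl group.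

Step 2
Reactants: 3 1-[2-hydroxy-4-(2-methylbut-3-yn-2-yloxy)phenyl]ethan-1-one
Product: 4 1-[2-hydroxy-4-(2-methylbut-3-en-2-yloxy)phenyl]ethan-1-one
Conditions: H2 (1 atm), Pd/CaCO3 poisoned with Pb(OAc)2, quinoline, EtOAc, rt
Reagents that add atoms: none
Why: Lindlar semihydrogenation should stop at the terminal alkene on the poisoned palladium surface and leave the aryl ketone untouched, giving the 1,1-dimethylallyl ether that later serves as the latent C8 prenyl group.

Step 3
Reactants: 5 4-hydroxybenzaldehyde; 6 prenyl bromide (1-bromo-3-methylbut-2-ene)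
Product: 7 4-hydroxy-3-(3-methylbut-2-en-1-yl)benzaldehyde
Conditions: 10% aq. KOH, rt
Reagents that add atoms: prenyl bromide (6), CC(C)=CCBr
Why: Ortho C-alkylation of a phenoxide (C-prenylation) is favoured in water, where hydrogen bonding shields the phenoxide oxygen, and the para position is blocked by the formyl group, so the allylic bromide should be taken up at C3.

Step 4
Reactants: 7 4-hydroxy-3-(3-methylbut-2-en-1-yl)benzaldehyde; 2 3-chloro-3-methylbut-1-yne
Product: 8 3-(3-methylbut-2-en-1-yl)-4-(2-methylbut-3-yn-2-yloxy)benzaldehyde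
Conditions: DBU, CuCl2·2H2O (cat.), MeCN, 0 °C to rt
Reagents that add atoms: 3-chloro-3-methylbut-1-yne (2), CC(C)(Cl)C#C
Why: Copper-catalysed propargylic O-alkylation of phenols with tertiary propargylic chlorides under amidine base works best for electron-poor phenols such as this para-formylphenol and should tolerate the ortho prenyl group and the aldehyde at 0 °C.

Step 5
Reactants: 4 1-[2-hydroxy-4-(2-methylbut-3-en-2-yloxy)phenyl]ethan-1-one; 8 3-(3-methylbut-2-en-1-yl)-4-(2-methylbut-3-yn-2-yloxy)benzaldehyde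
Product: 10 (E)-1-[2-hydroxy-4-(2-methylbut-3-en-2-yloxy)phenyl]-3-[3-(3-methylbut-2-en-1-yl)-4-(2-methylbut-3-yn-2-yloxy)phenyl]prop-2-en-1-one, via aldol adduct 9 (not isolated)
Conditions: KOH, EtOH/H2O, 0 °C to rt; then aq. citric acid to pH 6
Reagents that add atoms: none
Why: In this Claisen–Schmidt aldol condensation the enolate of the aryl methyl ketone adds to the non-enolisable aldehyde and aldol 9 dehydrates by E1cB to the conjugated (E)-chalcone, while both tertiary ethers and the alkyne are inert to hydroxide.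

Step 6
Reactants: 10 (E)-1-[2-hydroxy-4-(2-methylbut-3-en-2-yloxy)phenyl]-3-[3-(3-methylbut-2-en-1-yl)-4-(2-methylbut-3-yn-2-yloxy)phenyl]prop-2-en-1-one
Product: 11 (2S)-7-(2-methylbut-3-en-2-yloxy)-2-[3-(3-methylbut-2-en-1-yl)-4-(2-methylbut-3-yn-2-yloxy)phenyl]-2,3-dihydro-4H-chromen-4-one
Conditions: quinidine- or quinine-derived 9-epi-thiourea 1-[3,5-bis(trifluoromethyl)phenyl]-3-(6'-methoxycinchonan-9-yl)thiourea (10–20 mol %; pseudoenantiomer selected for 2S), toluene, rt
Reagents that add atoms: none
Why: In this asymmetric intramolecular oxa-Michael addition (6-endo-trig) under bifunctional cinchona thiourea catalysis the quinuclidine nitrogen activates the 2'-OH and the thiourea binds the enone carbonyl, so the phenol oxygen should be delivered to one face of the β-carbon and C2 is set as S by the catalyst.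

Step 7
Reactants: 11 (2S)-7-(2-methylbut-3-en-2-yloxy)-2-[3-(3-methylbut-2-en-1-yl)-4-(2-methylbut-3-yn-2-yloxy)phenyl]-2,3-dihydro-4H-chromen-4-one
Product: 15 (2S)-2-[2,2-dimethyl-8-(3-methylbut-2-en-1-yl)-2H-chromen-6-yl]-7-hydroxy-8-(3-methylbut-2-en-1-yl)-2,3-dihydro-4H-chromen-4-one, via 8-prenylphenol 12 (not isolated), via allenylphenol 13 (not isolated), via ortho-quinone methide 14 (not isolated)
Conditions: degassed o-xylene, 145 °C, sealed tube, Ar
Reagents that add atoms: none
Why: Heating should trigger two aromatic Claisen events: the 1,1-dimethylallyl ether shifts [3,3] from O7 to C8 and enolises to phenol 12, then the 1,1-dimethylpropargyl ether shifts [3,3] to C5' and enolises to allenylphenol 13, whose 1,5-hydrogen shift gives ortho-quinone methide 14, which cyclises to 15. The closest known reaction types are the aromatic Claisen rearrangement of aryl 1,1-dimethylallyl ethers to ortho-prenylphenols and the thermal rearrangement of aryl 1,1-dimethylpropargyl ethers to 2,2-dimethyl-2H-chromenes, here run in one pot. The pyran ring is closed by thermal disrotatory oxa-6π electrocyclisation of the Z-dienone in 14, which forms the O–C(CH3)2 bond after the C5'–CH bond was made by the [3,3] shift. No new stereocentre arises, and C2 (S) from step 6 should be carried through because the medium is neutral, aprotic and free of base, so retro-oxa-Michael opening of ring C is not catalysed. Regioselectivity on ring B is secured by the prenyl group at C3', which leaves C5' as the only ortho carbon that can rearomatise, and on ring A by the vinylogous-ester conjugation O1–C8a–C4a–C4=O, which raises the double-bond character of C7–C8 and directs the allyl unit to C8 and not to C6, as with 7-allyloxy-coumarins and -chromanones. The order in which the two ethers rearrange does not matter, since both react under the same conditions and neither product phenol can react further without an oxidant.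

Compound list
1 | 2,4-dihydroxyacetophenone | CC(=O)c1ccc(O)cc1O | starting material
2 | 3-chloro-3-methylbut-1-yne | CC(C)(Cl)C#C | starting material
3 | 1-[2-hydroxy-4-(2-methylbut-3-yn-2-yloxy)phenyl]ethan-1-one | CC(=O)c1ccc(OC(C)(C)C#C)cc1O | intermediate
4 | 1-[2-hydroxy-4-(2-methylbut-3-en-2-yloxy)phenyl]ethan-1-one | CC(=O)c1ccc(OC(C)(C)C=C)cc1O | intermediate
5 | 4-hydroxybenzaldehyde | O=Cc1ccc(O)cc1 | starting material
6 | prenyl bromide (1-bromo-3-methylbut-2-ene) | CC(C)=CCBr | starting material
7 | 4-hydroxy-3-(3-methylbut-2-en-1-yl)benzaldehyde | CC(C)=CCc1cc(C=O)ccc1O | intermediate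
8 | 3-(3-methylbut-2-en-1-yl)-4-(2-methylbut-3-yn-2-yloxy)benzaldehyde | CC(C)=CCc1cc(C=O)ccc1OC(C)(C)C#C | intermediate
9 | racemic aldol adduct 3-hydroxy-1-[2-hydroxy-4-(2-methylbut-3-en-2-yloxy)phenyl]-3-[3-(3-methylbut-2-en-1-yl)-4-(2-methylbut-3-yn-2-yloxy)phenyl]propan-1-one | C=CC(C)(C)Oc1ccc(C(=O)CC(O)c2ccc(OC(C)(C)C#C)c(CC=C(C)C)c2)c(O)c1 | intermediate (not isolated)
10 | (E)-1-[2-hydroxy-4-(2-methylbut-3-en-2-yloxy)phenyl]-3-[3-(3-methylbut-2-en-1-yl)-4-(2-methylbut-3-yn-2-yloxy)phenyl]prop-2-en-1-one | C=CC(C)(C)Oc1ccc(C(=O)/C=C/c2ccc(OC(C)(C)C#C)c(CC=C(C)C)c2)c(O)c1 | intermediate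
11 | (2S)-7-(2-methylbut-3-en-2-yloxy)-2-[3-(3-methylbut-2-en-1-yl)-4-(2-methylbut-3-yn-2-yloxy)phenyl]-2,3-dihydro-4H-chromen-4-one | CC(C)=CCc1cc([C@@H]2CC(=O)c3ccc(OC(C)(C)C=C)cc3O2)ccc1OC(C)(C)C#C | intermediate
12 | (2S)-7-hydroxy-8-(3-methylbut-2-en-1-yl)-2-[3-(3-methylbut-2-en-1-yl)-4-(2-methylbut-3-yn-2-yloxy)phenyl]-2,3-dihydro-4H-chromen-4-one | CC(C)=CCc1cc([C@@H]2CC(=O)c3ccc(O)c(CC=C(C)C)c3O2)ccc1OC(C)(C)C#C | intermediate (not isolated)
13 | (2S)-7-hydroxy-2-[4-hydroxy-3-(3-methylbuta-1,2-dien-1-yl)-5-(3-methylbut-2-en-1-yl)phenyl]-8-(3-methylbut-2-en-1-yl)-2,3-dihydro-4H-chromen-4-one | CC(C)=CCc1cc([C@@H]2CC(=O)c3ccc(O)c(CC=C(C)C)c3O2)cc(C=C=C(C)C)c1O | intermediate (not isolated)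
14 | ortho-quinone methide (2S)-7-hydroxy-8-(3-methylbut-2-en-1-yl)-2-[(3Z)-5-(3-methylbut-2-en-1-yl)-3-(3-methylbut-2-en-1-ylidene)-4-oxocyclohexa-1,5-dien-1-yl]-2,3-dihydro-4H-chromen-4-one | CC(C)=C/C=C1/C=C([C@@H]2CC(=O)c3ccc(O)c(CC=C(C)C)c3O2)C=C(CC=C(C)C)C1=O | intermediate (not isolated)
15 | (2S)-2-[2,2-dimethyl-8-(3-methylbut-2-en-1-yl)-2H-chromen-6-yl]-7-hydroxy-8-(3-methylbut-2-en-1-yl)-2,3-dihydro-4H-chromen-4-one | CC(C)=CCc1cc([C@@H]2CC(=O)c3ccc(O)c(CC=C(C)C)c3O2)cc2c1OC(C)(C)C=C2 | target

Total step count: 7 steps.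
Longest linear sequence: 5 steps (steps 1, 2, 5, 6, 7, or equally steps 3, 4, 5, 6, 7).

Steps most likely to fail

Step 7 (key step). The prolonged heating may erode the configuration at C2 through reversible opening of ring C, and part of the allyl unit may migrate to C6 instead of C8. Fallback, setting out from 11 and coming back at 15: 11 is heated only to about 105 °C in toluene, where the lower-barrier 1,1-dimethylallyl shift should run alone, and 8-prenylphenol 12 is isolated and freed from any C6 isomer by chromatography. The pyran ring is then closed at room temperature by gold-catalysed 6-endo-dig hydroarylation of the propargyl ether at C5' (Ph3PAuNTf2 cat., CH2Cl2), a π-acid pathway in place of the thermal sigmatropic cascade, to give 15. This fallback makes no compound outside the list (F0).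

Step 6. The unactivated chalcone may cyclise slowly and reversibly, so that the facial selectivity is poor or is lost by equilibration through the chalcone. Fallback, setting out from 10 and coming back at 11: 10 is cyclised without stereocontrol (NaOAc, EtOH, 70 °C) to racemic 7-(2-methylbut-3-en-2-yloxy)-2-[3-(3-methylbut-2-en-1-yl)-4-(2-methylbut-3-yn-2-yloxy)phenyl]-2,3-dihydro-4H-chromen-4-one F1. Kinetic resolution by asymmetric transfer hydrogenation (RuCl[(R,R)-TsDPEN](p-cymene), HCO2H/Et3N, EtOAc, rt) should then reduce the 2R enantiomer to (2R,4R)-7-(2-methylbut-3-en-2-yloxy)-2-[3-(3-methylbut-2-en-1-yl)-4-(2-methylbut-3-yn-2-yloxy)phenyl]-3,4-dihydro-2H-chromen-4-ol F2 and leave the 2S ketone 11, which is separated by chromatography.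

Step 3. The phenoxide may be alkylated at oxygen or twice at carbon, so that mono-C-prenylation is unselective. Fallback, setting out from 5 and coming back at 7: O-alkylation of 5 with 2 (DBU, CuCl2·2H2O cat., MeCN, 0 °C) should give 4-(2-methylbut-3-yn-2-yloxy)benzaldehyde F3. Semihydrogenation (H2, Pd/CaCO3 poisoned with Pb(OAc)2, quinoline, EtOAc) should give 4-(2-methylbut-3-en-2-yloxy)benzaldehyde F4, and aromatic Claisen rearrangement (N,N-diethylaniline, 130 °C) moves the allyl unit to the ortho carbon to give 7.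

Further compounds
F0 | step 7 | none | none
F1 | step 6 | racemic 7-(2-methylbut-3-en-2-yloxy)-2-[3-(3-methylbut-2-en-1-yl)-4-(2-methylbut-3-yn-2-yloxy)phenyl]-2,3-dihydro-4H-chromen-4-one | CC(C)=CCc1cc(C2CC(=O)c3ccc(OC(C)(C)C=C)cc3O2)ccc1OC(C)(C)C#C
F2 | step 6 | (2R,4R)-7-(2-methylbut-3-en-2-yloxy)-2-[3-(3-methylbut-2-en-1-yl)-4-(2-methylbut-3-yn-2-yloxy)phenyl]-3,4-dihydro-2H-chromen-4-ol | CC(C)=CCc1cc([C@H]2C[C@@H](O)c3ccc(OC(C)(C)C=C)cc3O2)ccc1OC(C)(C)C#C
F3 | step 3 | 4-(2-methylbut-3-yn-2-yloxy)benzaldehyde | C#CC(C)(C)Oc1ccc(C=O)cc1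
F4 | step 3 | 4-(2-methylbut-3-en-2-yloxy)benzaldehyde | C=CC(C)(C)Oc1ccc(C=O)cc1
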